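A small charge of catalyst, 15 mol% on G, has to turn G into X in this flask, so I asked how long it lasts before asking what Q does to it.

- teal: G 0.048 M; Q 1.05 equiv; J 15 mol%; the very flask that is asked about, followed so far
- flask: G 0.048 M; Q 1.05 equiv; J 15 mol%; volume of the second phase over the first 2.0
teal run (percent of the G charged)

| time / h | X / % |
|---|---|
| 0.167 | 1.7 |
| 0.500 | 4.1 |
| 0.833 | 5.6 |
| 1.33 | 8.7 |
| 2.00 | 13.3 |
| 2.50 | 15.7 |
| 3.00 | 17.7 |

(scatter of a reading: 0.5 percentage points)
- in the second phase: Q, E; everything else is in the first
- charges count per volume of the first phase; a concentration in a rate is the amount of a species over the volume of its own phase; every rate counts per litre of the first phase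
- steps under discussion: J + Q <-> Z + E; G + Z -> X + J; Z -> D
- the earlier runs hold the two phases in the same ratio of volumes as the flask asked about
- no earlier run changes the charge of Q; that part of a forecast is a guess
- apparent order in Q when 30% of the G are converted (percent change of the rate of making X for one percent more Q charged)
- factor on the rate of making X when 30% of the G are converted if Q is charged twice over

I counted progress as y, minus the natural logarithm of the fraction of G left. I began with the main step: with Z held steady, G + Z → X + J makes y climb in a straight line. The teal run gave a slope of 0.0837 h⁻¹ up to 0.500 h, and 30% conversion means y = 0.357, so that conversion would come at 4.26 h.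

But from 0.500 h to 3.00 h the slope was 0.0612 h⁻¹, lower, so I added Z → D. Both steps start from Z, so the y gained per catalyst lost is a constant, the partition ratio, whatever share of the catalyst is Z. Integrating with that share held steady, y rises along a falling exponential towards a limit. The two slopes, each carrying the scatter of the readings, gave the working catalyst a decay constant of 0.209 h⁻¹ and y a limit of 0.422. In X that limit reads 34.4%, my estimate of the ceiling: the fraction of G the charged catalyst converts before it has become D. At 30% conversion, 15.4% of the catalyst would still be working, as J or Z, and the time stretches to 8.94 h.

Last I added the exchange J + Q ⇌ Z + E, taken as fast. In my reckoning, at fixed conversion the partition ratio keeps the working catalyst the same when more Q is charged, so Q acts through φ, the share of the working catalyst that is Z. Per G charged, about 0.600 of Q remains, and the order is one minus φ, times the charge over that remainder. The readings don't show φ, so I guessed 0.7, which gave an order of 0.525 and a factor of 1.24.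

The forecast gave 0.6 (0.25 to 1) and 1.35 (1.1 to 1.85), above mine, adding “No run varies Q, so this stays a guess”.

The flask gives an order of 0.38 and a factor of 1.16, with 19.4% of the catalyst standing as Z at that conversion.

    J + Q ⇌ Z + E (K = 2.88, k = 946 M⁻¹ h⁻¹)
    G + Z → X + J (k = 13.4 M⁻¹ h⁻¹)
    Z → D (k = 0.203 h⁻¹)

Against my ceiling of 34.4%, X in the flask reached 37.8% after 60.0 h. Q stands in neither G + Z → X + J nor Z → D, so with Q charged twice over my ceiling stays at 34.4%, above 30%, and that run reached 30% conversion in 0.899 of the time.

The runs come from a simulation from invented constants; noise was put on by code.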